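**Remark on the chemistry:** germacrane numbers are used for atoms throughout (ring C1–C10, lactone or furan carbons C11–C13, C14 on C10, C15 on C4); in the bicyclic compounds benzofuran positions 2, 3, 3a, 4, 5, 6, 7, 7a are C12, C11, C7, C8, C9, C10, C5, C6. TBS is tert-butyldimethylsilyl. The configuration of the C5/C10 pair relative to C8 is erased in the key step; only its trans relationship matters.

## Analysis of the target

The target is a germacranolide: a ten-membered carbocycle (C1–C10) fused at C6–C7 to an α,β-unsaturated γ-lactone (O on C6, C12 carbonyl, C7=C11). C11 carries an acetoxymethyl group (C13) and C8 carries a (Z)-2-methylbut-2-enoate (angelate). There are six stereocentres, 1R, 4R, 5R, 6S, 8S and 10R. Both oxiranes are trans (C9 trans to C2, C3 trans to C6), so each is the epoxide of an E ring alkene. O6 and O8 lie on one face across the planar C7, and the two methyl groups lie on the other. The oxiranes are open to acid-triggered transannular attack, the angelate isomerises easily to the tiglate, and the lactone γ-proton (C6–H) sits next to an epoxide and vinylogous to an allylic acetate, so base is a hazard late in the route. The difficulty is a medium ring with two defined alkene geometries and only two conventional carbinol centres (C6, C8) to steer everything else. The feature used is that C1=C10 and C4=C5 flank the C2–C3 bond as a 1,5-diene, so the ten-membered ring is the Cope isomer of a cyclohexane joined at C5–C10, while C6, C7, C11 and C12 can travel through strongly basic steps as a furan.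

## Retrosynthetic reasoning

31 ⇒ 29. The four oxirane C–O bonds are cut first. Both epoxides go back to the E alkenes C1=C10 and C4=C5 of 29. They are placed last because the diepoxide tolerates neither acid nor the base and heat of the acylations. The forward step must deliver oxygen to the outer face of both ring alkenes (through monoepoxide 30) and leave the electron-poor angelate and lactone alkenes alone.

29 ⇒ 28 ⇒ 27 ⇒ 26. The ester C–O bonds at O8 and O13 are cut next. With both oxygens as silyl ethers in 26, one fluoride treatment frees diol 27, the primary alcohol is acetylated first on reactivity (28), and the angelate goes on second without a nucleophilic catalyst.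

26 ⇒ 24 ⇒ 21 ⇒ 20. The lactone is traced to a furan by removing the C12 carbonyl oxygen and the C6–H bond. The gain is a group that survives alkoxide, organolithium and hydride chemistry. Forward, a silyl group at C12 (21) directs photo-oxygenation so that C12 becomes the carboxyl carbon (through 22 and 23 to lactol 24), and reduction of the C6 ketone (through 25) must set C6 under the influence of C8.

20 ⇒ 19. The C5–H bond is exchanged for a C5 triflate. This is the form in which the enolate geometry of the ring expansion can be stored and then removed with retention.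

19 ⇒ 18 ⇒ 17 ⇒ 16. This is the key disconnection: C2–C3 is broken and C5–C10 is re-formed, which contracts the ten-membered ring to a cyclohexanol carrying vinyl on C10 and isopropenyl on C5. The cut is made here because it removes the medium ring and both stereogenic alkenes at once and leaves a six-membered ring on which stereocontrol is conventional. The forward reaction must pass through a chair with both ring bonds equatorial, which requires the two alkenyl groups of 16 to be trans.

16 ⇒ 14 + 15. The C4–C5 bond is cut, giving the non-enolisable ketone 14 and isopropenylmagnesium bromide 15. The addition must occur anti to the vinyl group.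

14 ⇒ 13 ⇒ 10. The C10–C14 bond is cut, then the C10=C1 bond of ethylidene ketone 13 (made from 10 through 11 and 12). Vinyl is introduced first and methyl last, because the group that enters last enters anti to the C8 silyl ether; this order places vinyl cis to O8 as in 14.

10 ⇒ 9 ⇒ 8 ⇒ 7 ⇒ 6. The C5 carbonyl is traced to a C–H oxidation of the methylene on the furan α-carbon. It is done on ester 6, where the ester deactivates the furan ring and the only other furylic C–H (C8–H) is poorly aligned and shielded. The price is a reduction, silylation and re-oxidation sequence (8, 9, 10) to turn the ester into the silyloxymethyl group.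

6 ⇒ 5 ⇒ 4 ⇒ 1 + 2. The furan is cut at C7–C11 and O–C12, which leads to cyclohexane-1,3-dione 1 and ethyl bromopyruvate 2 (through adduct 3). The annulation places the ketone at C8 and the ester at C11, and a catalyst-controlled reduction of 4 sets C8 in 5, the only stereocentre that is carried through the ring expansion.

## Alternatives that were turned down

Alternative 1: The ring alkenes C1=C10 and C4=C5 are cut as the two σ-bonds of a [2+2] photoadduct. In the forward sense excited 3-methylcyclohex-2-enone A2 would add to methyl cyclobut-1-ene-1-carboxylate A3 to give the head-to-head tricyclic keto ester A1. Heating would then break the two cyclobutane bonds that were not made by light (C5–C10 and C1–C4) and release a cyclodeca-1,5-diene. In its favour, the ten-membered carbocycle appears in two steps from very simple materials; on step count to the ring it is stronger than the chosen route. Against it for this target: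
- the photoaddition is racemic and A1 offers no handle for absolute control;
- the thermolysis runs at temperatures where cyclodeca-1,5-dienes equilibrate by Cope rearrangement and where one alkene is typically formed cis, so the E,E geometry is not secured;
- C15 arrives as an ester that must be reduced to methyl, C6 as a bare ketone, C8 without oxygen, and the lactone carbons are missing.

The chosen strategy is longer to the ring, but it fixes both geometries in a chair transition state and carries C8 and the masked lactone through the ring-forming step.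

Alternative 2: The lactone C7=C11 bond is cut. A malonate half-ester on O6 of a cyclodecadienyl C7 ketone would condense under an amine–carboxylic acid catalyst and close the butenolide A4, in which C13 is an allyl ester. In its favour, C6 is set before the lactone exists, so no late ketone reduction has to be trusted, and C13 is already oxidised; on these two points it is stronger than the chosen route. Against it:
- the step builds only the five-membered ring, and the ten-membered ketol with both E alkenes and the C6 and C8 centres must already exist, which is the real problem and is left open;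
- the C7 ketone is flanked by two oxygen-bearing stereocentres that can epimerise or eliminate under the condensation conditions;
- the C13 ester must later be reduced beside the lactone.

The chosen strategy spends its key step on the medium ring and the alkene geometry and makes the lactone from a group that is inert until then.

Alternative 3: The same C5–C10 bond is cut as in the chosen plan, but by a photochemical six-electron ring opening of a trans-fused eudesma-1,3-dienolide from the chiral pool. This would give the triene lactone A5 with a Z C2=C3 bond. In its favour, absolute configuration, C6 and the closed lactone come with the starting material, and one photochemical step makes the ten-membered ring; on the lactone stereochemistry it is stronger. Against it: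
- the opening is reversible and the triene recloses thermally;
- the central alkene of a conjugated triene would have to be saturated selectively;
- A5 has no oxygen at C8 or C13 and no C7=C11 bond, so three functionalisations at unactivated positions would follow, and the C7 and C11 centres bought from the chiral pool would be destroyed.

The chosen strategy breaks the same bond thermally near room temperature with the oxygen pattern at C8, C12 and C13 already in place.

Key step: step 11

## Route

Step 1
Reactants: 1 cyclohexane-1,3-dione; 2 ethyl bromopyruvate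
Product: 4 ethyl 4-oxo-4,5,6,7-tetrahydro-1-benzofuran-3-carboxylate, via hydroxydihydrofuran adduct 3 (not isolated)
Conditions: K2CO3, EtOH, 0 °C to rt; then H2SO4 (cat.), 60 °C
Reagents that add atoms: none
Why: Feist–Benary furan annulation: C2 of the dione adds to the ketone of 2 and the enol oxygen displaces bromide to give adduct 3, which loses water under acid to the furan; the ester necessarily ends on the furan β-carbon (C11) next to the ring ketone (C8).

Step 2
Reactants: 4 ethyl 4-oxo-4,5,6,7-tetrahydro-1-benzofuran-3-carboxylate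
Product: 5 ethyl (4S)-4-hydroxy-4,5,6,7-tetrahydro-1-benzofuran-3-carboxylate
Conditions: (R)-2-methyl-CBS-oxazaborolidine (10 mol %), BH3·SMe2, THF, −20 °C; then MeOH
Reagents that add atoms: none
Why: CBS reduction; the furan-bearing side acts as the large group as in aryl alkyl ketones, so the (R)-catalyst should give the (S)-carbinol, which is C8 of the target and the only stereocentre carried through the key step.

Step 3
Reactants: 5 ethyl (4S)-4-hydroxy-4,5,6,7-tetrahydro-1-benzofuran-3-carboxylate
Product: 6 ethyl (4S)-4-(TBSO)-4,5,6,7-tetrahydro-1-benzofuran-3-carboxylate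
Conditions: TBSCl, imidazole, DMF, rt
Reagents that add atoms: tert-butyldimethylsilyl chloride, CC(C)(C)[Si](C)(C)Cl
Why: Standard silylation of a secondary alcohol; the silyl ether masks O8 until step 16 and its bulk is used for facial control in steps 9 and 10.

Step 4
Reactants: 6 ethyl (4S)-4-(TBSO)-4,5,6,7-tetrahydro-1-benzofuran-3-carboxylate
Product: 7 ethyl (4S)-4-(TBSO)-7-oxo-4,5,6,7-tetrahydro-1-benzofuran-3-carboxylate
Conditions: Rh2(cap)4 (1 mol %), t-BuOOH (70% aq.), NaHCO3, ClCH2CH2Cl, 40 °C
Reagents that add atoms: tert-butyl hydroperoxide, CC(C)(C)OO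
Why: Radical benzylic-type C–H oxidation with t-BuOOH catalysed by dirhodium tetracaprolactamate; C5 is the only methylene on the furan α-carbon and its pseudoaxial C–H bond overlaps with the ring π system, whereas C8–H lies near the ring plane beside the ester and is shielded by the silyl group. The ester keeps the furan ring itself inert to the peroxyl radical.

Step 5
Reactants: 7 ethyl (4S)-4-(TBSO)-7-oxo-4,5,6,7-tetrahydro-1-benzofuran-3-carboxylate
Product: 8 (4S,7RS)-4-(TBSO)-3-(hydroxymethyl)-4,5,6,7-tetrahydro-1-benzofuran-7-ol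
Conditions: LiAlH4, THF, 0 °C
Reagents that add atoms: none
Why: Hydride reduction of ester and ketone together; the C5 carbinol forms as a mixture that does not matter because step 7 returns it to the ketone.

Step 6
Reactants: 8 (4S,7RS)-4-(TBSO)-3-(hydroxymethyl)-4,5,6,7-tetrahydro-1-benzofuran-7-ol
Product: 9 (4S,7RS)-4-(TBSO)-3-[(TBSO)methyl]-4,5,6,7-tetrahydro-1-benzofuran-7-ol
Conditions: TBSCl (1.05 equiv), imidazole, CH2Cl2, −20 °C
Reagents that add atoms: tert-butyldimethylsilyl chloride, CC(C)(C)[Si](C)(C)Cl
Why: Selective silylation of the primary furylic alcohol over the secondary one on steric grounds.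

Step 7
Reactants: 9 (4S,7RS)-4-(TBSO)-3-[(TBSO)methyl]-4,5,6,7-tetrahydro-1-benzofuran-7-ol
Product: 10 (4S)-4-(TBSO)-3-[(TBSO)methyl]-5,6-dihydro-1-benzofuran-7(4H)-one
Conditions: MnO2, CH2Cl2, rt
Reagents that add atoms: none
Why: MnO2 oxidation of an activated (furylic) secondary alcohol under neutral conditions, which avoids ionisation of the C8 silyl ether and aromatisation of the six-membered ring.

Step 8
Reactants: 10 (4S)-4-(TBSO)-3-[(TBSO)methyl]-5,6-dihydro-1-benzofuran-7(4H)-one
Product: 13 (4S,6E)-4-(TBSO)-3-[(TBSO)methyl]-6-ethylidene-5,6-dihydro-1-benzofuran-7(4H)-one, via aldol adduct 11 (not isolated), via aldol mesylate 12 (not isolated)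
Conditions: LiN(i-Pr)2, THF, −78 °C; CH3CHO; AcOH; then MsCl, Et3N, CH2Cl2, 0 °C; DBU, rt
Reagents that add atoms: acetaldehyde, CC=O
Why: Directed aldol condensation: C10 is the only enolisable position of 10, the lithium enolate adds to acetaldehyde, and mesylation followed by E1cB elimination gives the conjugated ethylidene ketone, E by strain relief.

Step 9
Reactants: 13 (4S,6E)-4-(TBSO)-3-[(TBSO)methyl]-6-ethylidene-5,6-dihydro-1-benzofuran-7(4H)-one
Product: 14 (4S,6S)-4-(TBSO)-3-[(TBSO)methyl]-6-methyl-6-vinyl-5,6-dihydro-1-benzofuran-7(4H)-one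
Conditions: LiN(i-Pr)2, THF–DMPU, −78 °C; MeI, −78 to −40 °C
Reagents that add atoms: iodomethane, CI
Why: Deconjugative α-alkylation of an extended enolate: γ-deprotonation of the ethylidene methyl gives the dienolate, which is methylated at C10 and leaves the vinyl group; iodomethane should enter anti to the pseudoaxial C8 silyl ether (1,3 to C10), so vinyl ends cis to O8 (6S).

Step 10
Reactants: 14 (4S,6S)-4-(TBSO)-3-[(TBSO)methyl]-6-methyl-6-vinyl-5,6-dihydro-1-benzofuran-7(4H)-one; 15 isopropenylmagnesium bromide
Product: 16 (4S,6S,7R)-4-(TBSO)-3-[(TBSO)methyl]-6-methyl-7-(prop-1-en-2-yl)-6-vinyl-4,5,6,7-tetrahydro-1-benzofuran-7-ol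
Conditions: CeCl3 (anhydrous), THF, −78 °C; then aq. NH4Cl
Reagents that add atoms: none
Why: 1,2-Addition of an organocerium reagent to a hindered, non-enolisable ketone; in the half-chair that keeps the C8 silyl ether pseudoaxial the cis vinyl group at C10 is axial, and attack anti to it should place isopropenyl trans to vinyl (7R), the relationship the key step needs.

Step 11
Reactants: 16 (4S,6S,7R)-4-(TBSO)-3-[(TBSO)methyl]-6-methyl-7-(prop-1-en-2-yl)-6-vinyl-4,5,6,7-tetrahydro-1-benzofuran-7-ol
Product: 19 (8S,1(10)E,4Z)-8,13-bis(TBSO)-6,12-epoxygermacra-1(10),4,6,11-tetraen-5-yl trifluoromethanesulfonate, via potassium alkoxide 17 (not isolated), via potassium enolate 18 (not isolated)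
Conditions: KH, 18-crown-6, THF, 0 °C to rt; then PhNTf2, −78 to 0 °C
Reagents that add atoms: N-phenylbis(trifluoromethanesulfonimide), FC(F)(F)S(=O)(=O)N(c1ccccc1)S(=O)(=O)C(F)(F)F
Why: KH with 18-crown-6 gives the free potassium alkoxide 17, whose C5–C10 bond is weakened by the oxyanion, and the 1,5-diene C2=C1–C10–C5–C4=C3 undergoes a [3,3]-sigmatropic shift at or below room temperature. The closest known reaction type is the anionic oxy-Cope ring expansion of trans-1,2-dialkenylcyclohexanols to (E)-cyclodec-5-enone enolates. The ten-membered ring is not closed end to end; it arises by ring expansion, C2–C3 forming across a six-membered chair transition state while the cyclohexane bond C5–C10 breaks. No stereocentre is created and C8 is untouched; the new stereochemical elements are the two alkene geometries. Because vinyl and isopropenyl are trans and both equatorial, the ring bonds C10–C9 and C5–C6 sit equatorially in the chair, so C9 ends trans to C2 and C6 trans to C3, with the axial oxyanion cis to C3 (hence 4Z by the sequence rule although both ring bonds are trans). The furan conjugates with the developing enolate, which lowers the barrier and leaves enolate 18 as the only basic species. The step needs chair over boat and O- over C-sulfonylation; the first is secured by the diequatorial trans arrangement in 16, the second by the hard potassium enolate and PhNTf2 at low temperature, which stores the C4=C5 geometry in triflate 19.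

Step 12
Reactants: 19 (8S,1(10)E,4Z)-8,13-bis(TBSO)-6,12-epoxygermacra-1(10),4,6,11-tetraen-5-yl trifluoromethanesulfonate
Product: 20 (8S,1(10)E,4E)-8,13-bis(TBSO)-6,12-epoxygermacra-1(10),4,6,11-tetraene
Conditions: Pd(OAc)2 (5 mol %), PPh3, HCO2H, n-Bu3N, DMF, 40 °C
Reagents that add atoms: none
Why: Palladium-catalysed formate reduction of an alkenyl triflate (oxidative addition, formate-to-hydride exchange with loss of CO2, reductive elimination) with retention of alkene geometry; 40 °C is well below the temperature at which the 1,5-diene would undergo Cope rearrangement.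

Step 13
Reactants: 20 (8S,1(10)E,4E)-8,13-bis(TBSO)-6,12-epoxygermacra-1(10),4,6,11-tetraene
Product: 21 (8S,1(10)E,4E)-8,13-bis(TBSO)-12-(trimethylsilyl)-6,12-epoxygermacra-1(10),4,6,11-tetraene
Conditions: s-BuLi, TMEDA, THF, −78 °C; Me3SiCl, −78 °C to rt
Reagents that add atoms: chlorotrimethylsilane, C[Si](C)(C)Cl
Why: α-Lithiation of the only free furan α-position, assisted by the neighbouring silyloxymethyl group, and silylation; the low temperature prevents silyl transfer from O13 to the lithiated carbon.

Step 14
Reactants: 21 (8S,1(10)E,4E)-8,13-bis(TBSO)-12-(trimethylsilyl)-6,12-epoxygermacra-1(10),4,6,11-tetraene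
Product: 24 (8S,1(10)E,4E)-8,13-bis(TBSO)-6-hydroxygermacra-1(10),4,7(11)-trien-12,6-olide (C6 epimers), via furan endoperoxide 22 (not isolated), via trimethylsilyl keto ester 23 (not isolated)
Conditions: O2, hν, tetraphenylporphyrin (cat.), CH2Cl2, −78 °C; then H2O, rt
Reagents that add atoms: oxygen, O=O
Why: [4+2] photo-oxygenation of the furan, much faster than the ene reaction of the trisubstituted alkenes at −78 °C, gives endoperoxide 22; a 1,2-shift of silicon from C12 to oxygen with O–O cleavage gives silyl ester 23. Hydrolysis and ring closure give the γ-hydroxybutenolide with C12 as the carbonyl carbon, a regiochemistry dictated by the silyl group.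

Step 15
Reactants: 24 (8S,1(10)E,4E)-8,13-bis(TBSO)-6-hydroxygermacra-1(10),4,7(11)-trien-12,6-olide
Product: 26 (6R,8S,1(10)E,4E)-8,13-bis(TBSO)germacra-1(10),4,7(11)-trien-12,6-olide, via sodium hydroxy carboxylate 25 (not isolated)
Conditions: NaBH4, EtOH–THF, 0 °C; then aq. NaH2PO4 (pH 4–5)
Reagents that add atoms: none
Why: The lactol is in equilibrium with its open C6 keto carboxylate; NaBH4 reduces the ketone in the 1,2 sense and the hydroxy acid lactonises on mild acidification. With H8 held in the plane of the C7=C11 bond by allylic strain, the ring chain covers one face of the C6 carbonyl, and hydride from the open face should place O6 cis to O8 (6R at this stage, 6S in 31).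

Step 16
Reactants: 26 (6R,8S,1(10)E,4E)-8,13-bis(TBSO)germacra-1(10),4,7(11)-trien-12,6-olide
Product: 27 (6R,8S,1(10)E,4E)-8,13-dihydroxygermacra-1(10),4,7(11)-trien-12,6-olide
Conditions: Bu4NF, AcOH (1:1), THF, rt
Reagents that add atoms: none
Why: Fluoride cleavage of both silyl ethers, buffered with acetic acid so that the lactone γ-proton and the acid-sensitive 1,5-diene are both spared.

Step 17
Reactants: 27 (6R,8S,1(10)E,4E)-8,13-dihydroxygermacra-1(10),4,7(11)-trien-12,6-olide
Product: 28 (6R,8S,1(10)E,4E)-13-acetoxy-8-hydroxygermacra-1(10),4,7(11)-trien-12,6-olide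
Conditions: Ac2O (1.1 equiv), 2,4,6-collidine, CH2Cl2, −20 to 0 °C
Reagents that add atoms: acetic anhydride, CC(=O)OC(C)=O
Why: Selective acetylation of the primary allylic alcohol over the hindered secondary C8 alcohol with a weak, non-nucleophilic base.

Step 18
Reactants: 28 (6R,8S,1(10)E,4E)-13-acetoxy-8-hydroxygermacra-1(10),4,7(11)-trien-12,6-olide
Product: 29 (6R,8S,1(10)E,4E)-13-acetoxy-8-[(Z)-2-methylbut-2-enoyloxy]germacra-1(10),4,7(11)-trien-12,6-olide
Conditions: angelic acid, 2,4,6-trichlorobenzoyl chloride, Et3N, toluene, rt; then 28, 45 °C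
Reagents that add atoms: angelic acid, C/C=C(/C)C(O)=O
Why: Mixed-anhydride (Yamaguchi-type) esterification without a nucleophilic catalyst, since such catalysts isomerise angelates to tiglates; 45 °C keeps the diene below its Cope threshold.

Step 19
Reactants: 29 (6R,8S,1(10)E,4E)-13-acetoxy-8-[(Z)-2-methylbut-2-enoyloxy]germacra-1(10),4,7(11)-trien-12,6-olide
Product: 31 (1R,4R,5R,6S,8S,10R)-13-acetoxy-8-[(Z)-2-methylbut-2-enoyloxy]-1,10:4,5-diepoxygermacr-7(11)-en-12,6-olide (CNP0251711.2), via 1(10)-monoepoxide 30 (not isolated)
Conditions: dimethyldioxirane (2.5 equiv, acetone solution), CH2Cl2, −20 to 0 °C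
Reagents that add atoms: dimethyldioxirane, CC1(C)OO1
Why: Electrophilic epoxidation of the two electron-rich trisubstituted ring alkenes with a neutral oxidant whose only by-product is acetone, so that acid-triggered transannular opening of monoepoxide 30 is avoided; the lactone and angelate alkenes are electron-poor and should not react. Attack on the outer face of each alkene, in the conformer with both methyl groups on the face opposite to O6 and O8, should give the 1R,10R and 4R,5R oxiranes.

## Compound list

1 | cyclohexane-1,3-dione | O=C1CCCC(=O)C1 | starting material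
2 | ethyl bromopyruvate | CCOC(=O)C(=O)CBr | starting material
3 | ethyl 3-hydroxy-4-oxo-2,3,4,5,6,7-hexahydro-1-benzofuran-3-carboxylate (racemic adduct) | CCOC(=O)C1(O)COC2=C1C(=O)CCC2 | intermediate
4 | ethyl 4-oxo-4,5,6,7-tetrahydro-1-benzofuran-3-carboxylate | O=C1CCCc2occ(C(=O)OCC)c21 | intermediate
5 | ethyl (4S)-4-hydroxy-4,5,6,7-tetrahydro-1-benzofuran-3-carboxylate | O[C@H]1CCCc2occ(C(=O)OCC)c21 | intermediate
6 | ethyl (4S)-4-(TBSO)-4,5,6,7-tetrahydro-1-benzofuran-3-carboxylate | CC(C)(C)[Si](C)(C)O[C@H]1CCCc2occ(C(=O)OCC)c21 | intermediate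
7 | ethyl (4S)-4-(TBSO)-7-oxo-4,5,6,7-tetrahydro-1-benzofuran-3-carboxylate | CC(C)(C)[Si](C)(C)O[C@H]1CCC(=O)c2occ(C(=O)OCC)c21 | intermediate
8 | (4S,7RS)-4-(TBSO)-3-(hydroxymethyl)-4,5,6,7-tetrahydro-1-benzofuran-7-ol | CC(C)(C)[Si](C)(C)O[C@H]1CCC(O)c2occ(CO)c21 | intermediate
9 | (4S,7RS)-4-(TBSO)-3-[(TBSO)methyl]-4,5,6,7-tetrahydro-1-benzofuran-7-ol | CC(C)(C)[Si](C)(C)O[C@H]1CCC(O)c2occ(CO[Si](C)(C)C(C)(C)C)c21 | intermediate
10 | (4S)-4-(TBSO)-3-[(TBSO)methyl]-5,6-dihydro-1-benzofuran-7(4H)-one | CC(C)(C)[Si](C)(C)O[C@H]1CCC(=O)c2occ(CO[Si](C)(C)C(C)(C)C)c21 | intermediate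
11 | (4S)-4-(TBSO)-3-[(TBSO)methyl]-6-(1-hydroxyethyl)-5,6-dihydro-1-benzofuran-7(4H)-one (diastereomers) | CC(C)(C)[Si](C)(C)O[C@H]1CC(C(C)O)C(=O)c2occ(CO[Si](C)(C)C(C)(C)C)c21 | intermediate
12 | methanesulfonate of 11 | CC(C)(C)[Si](C)(C)O[C@H]1CC(C(C)OS(C)(=O)=O)C(=O)c2occ(CO[Si](C)(C)C(C)(C)C)c21 | intermediate
13 | (4S,6E)-4-(TBSO)-3-[(TBSO)methyl]-6-ethylidene-5,6-dihydro-1-benzofuran-7(4H)-one | CC(C)(C)[Si](C)(C)O[C@H]1C/C(=C\C)C(=O)c2occ(CO[Si](C)(C)C(C)(C)C)c21 | intermediate
14 | (4S,6S)-4-(TBSO)-3-[(TBSO)methyl]-6-methyl-6-vinyl-5,6-dihydro-1-benzofuran-7(4H)-one (vinyl cis to O8) | CC(C)(C)[Si](C)(C)O[C@H]1C[C@@](C)(C=C)C(=O)c2occ(CO[Si](C)(C)C(C)(C)C)c21 | intermediate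
15 | isopropenylmagnesium bromide | CC(=C)[Mg]Br | starting material
16 | (4S,6S,7R)-4-(TBSO)-3-[(TBSO)methyl]-6-methyl-7-(prop-1-en-2-yl)-6-vinyl-4,5,6,7-tetrahydro-1-benzofuran-7-ol (vinyl and isopropenyl trans) | CC(C)(C)[Si](C)(C)O[C@H]1C[C@@](C)(C=C)[C@](O)(C(C)=C)c2occ(CO[Si](C)(C)C(C)(C)C)c21 | intermediate
17 | potassium alkoxide of 16 | CC(C)(C)[Si](C)(C)O[C@H]1C[C@@](C)(C=C)[C@]([O-])(C(C)=C)c2occ(CO[Si](C)(C)C(C)(C)C)c21.[K+] | intermediate
18 | potassium (8S,1(10)E,4Z)-8,13-bis(TBSO)-6,12-epoxygermacra-1(10),4,6,11-tetraen-5-olate | CC(C)(C)[Si](C)(C)O[C@H]1C/C(C)=C/CC/C(C)=C(\[O-])c2occ(CO[Si](C)(C)C(C)(C)C)c21.[K+] | intermediate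
19 | (8S,1(10)E,4Z)-8,13-bis(TBSO)-6,12-epoxygermacra-1(10),4,6,11-tetraen-5-yl trifluoromethanesulfonate | CC(C)(C)[Si](C)(C)O[C@H]1C/C(C)=C/CC/C(C)=C(\OS(=O)(=O)C(F)(F)F)c2occ(CO[Si](C)(C)C(C)(C)C)c21 | intermediate
20 | (8S,1(10)E,4E)-8,13-bis(TBSO)-6,12-epoxygermacra-1(10),4,6,11-tetraene | CC(C)(C)[Si](C)(C)O[C@H]1C/C(C)=C/CC/C(C)=C/c2occ(CO[Si](C)(C)C(C)(C)C)c21 | intermediate
21 | (8S,1(10)E,4E)-8,13-bis(TBSO)-12-(trimethylsilyl)-6,12-epoxygermacra-1(10),4,6,11-tetraene | CC(C)(C)[Si](C)(C)O[C@H]1C/C(C)=C/CC/C(C)=C/c2oc([Si](C)(C)C)c(CO[Si](C)(C)C(C)(C)C)c21 | intermediate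
22 | 6,12-epidioxy adduct of 21 (2,3,7-trioxabicyclo[2.2.1]hept-5-ene across C6 and C12) | CC(C)(C)[Si](C)(C)O[C@H]1C/C(C)=C/CC/C(C)=C/C23OOC(O2)([Si](C)(C)C)C(CO[Si](C)(C)C(C)(C)C)=C13 | intermediate
23 | trimethylsilyl (8S,1(10)E,4E)-8,13-bis(TBSO)-6-oxogermacra-1(10),4,7(11)-trien-12-oate (C6 and C12 cis on C7=C11) | CC(C)(C)[Si](C)(C)O[C@H]1C/C(C)=C/CC/C(C)=C/C(=O)/C1=C(\C(=O)O[Si](C)(C)C)CO[Si](C)(C)C(C)(C)C | intermediate
24 | (8S,1(10)E,4E)-8,13-bis(TBSO)-6-hydroxygermacra-1(10),4,7(11)-trien-12,6-olide (C6 epimers) | CC(C)(C)[Si](C)(C)O[C@H]1C/C(C)=C/CC/C(C)=C/C2(O)OC(=O)C(CO[Si](C)(C)C(C)(C)C)=C12 | intermediate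
25 | sodium (6R,8S,1(10)E,4E)-8,13-bis(TBSO)-6-hydroxygermacra-1(10),4,7(11)-trien-12-oate | CC(C)(C)[Si](C)(C)O[C@H]1C/C(C)=C/CC/C(C)=C/[C@@H](O)/C1=C(\C([O-])=O)CO[Si](C)(C)C(C)(C)C.[Na+] | intermediate
26 | (6R,8S,1(10)E,4E)-8,13-bis(TBSO)germacra-1(10),4,7(11)-trien-12,6-olide | CC(C)(C)[Si](C)(C)O[C@H]1C/C(C)=C/CC/C(C)=C/[C@H]2OC(=O)C(CO[Si](C)(C)C(C)(C)C)=C12 | intermediate
27 | (6R,8S,1(10)E,4E)-8,13-dihydroxygermacra-1(10),4,7(11)-trien-12,6-olide | O[C@H]1C/C(C)=C/CC/C(C)=C/[C@H]2OC(=O)C(CO)=C12 | intermediate
28 | (6R,8S,1(10)E,4E)-13-acetoxy-8-hydroxygermacra-1(10),4,7(11)-trien-12,6-olide | O[C@H]1C/C(C)=C/CC/C(C)=C/[C@H]2OC(=O)C(COC(C)=O)=C12 | intermediate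
29 | (6R,8S,1(10)E,4E)-13-acetoxy-8-[(Z)-2-methylbut-2-enoyloxy]germacra-1(10),4,7(11)-trien-12,6-olide | C/C=C(/C)C(=O)O[C@H]1C/C(C)=C/CC/C(C)=C/[C@H]2OC(=O)C(COC(C)=O)=C12 | intermediate
30 | (1R,6R,8S,10R,4E)-13-acetoxy-8-[(Z)-2-methylbut-2-enoyloxy]-1,10-epoxygermacra-4,7(11)-dien-12,6-olide | C/C=C(/C)C(=O)O[C@H]1C[C@@]2(C)O[C@@H]2CC/C(C)=C/[C@H]2OC(=O)C(COC(C)=O)=C12 | intermediate
31 | (1R,4R,5R,6S,8S,10R)-13-acetoxy-8-[(Z)-2-methylbut-2-enoyloxy]-1,10:4,5-diepoxygermacr-7(11)-en-12,6-olide | C/C=C(/C)C(=O)O[C@H]1C[C@@]2(C)O[C@@H]2CC[C@@]2(C)O[C@@H]2[C@H]2OC(=O)C(COC(C)=O)=C12 | target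

## Step count and least certain steps

Total: 19 steps. Longest linear sequence: 19 steps (1 and 2 to 31; 15 enters at step 10).

**Step 11 (key step).** The rearrangement may leak through a boat transition state or a stepwise cleavage and recombination of the allyl unit, which would erode one alkene geometry. Sulfonylation of the enolate on oxygen may also be incomplete because residual KH consumes the triflating agent. Fallback: from 16 the rearrangement is run with KN(SiMe3)2 and 18-crown-6 and the enolate is quenched with Me3SiCl to the trimethylsilyl enol ether F6, which can be purified. MeLi in THF then regenerates the enolate with retained geometry and PhNTf2 gives 19.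

**Step 4.** Hydrogen abstraction may not discriminate fully between C5–H and the C8–H next to the silyl ether, or the peroxyl radical may attack the furan ring. Fallback: from 6, radical bromination (NBS, AIBN, PhCF3, 80 °C) gives the furylic bromide F1. Silver-assisted acetolysis (AgOAc, AcOH, rt) gives the acetate F2, and LiAlH4 reduces the ethyl ester and the acetate together to diol 8, where the route is rejoined.

**Step 10.** Addition may run through the other half-chair, with the C8 silyl ether pseudoequatorial and the C10 methyl axial. That would place isopropenyl cis to vinyl and, after rearrangement, give a cis ring alkene. Fallback: the C10 epimer is made from 10 by reversing the order of the two C10 substituents. LiN(i-Pr)2 and MeI give the methyl ketone F3. α-Vinylation of its enolate (LiN(SiMe3)2, vinyl bromide, Pd2(dba)3, P(t-Bu)3) puts vinyl anti to O8 in ketone F4. In F4 the same conformational preference makes vinyl axial, so the organocerium addition should give the trans-dialkenyl carbinol F5. The conditions of step 11 convert F5 through the same enolate 18 into 19.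

**Step 15.** Facial selectivity of the hydride at the C6 ketone depends on the conformation of a mobile ten-membered keto acid and may be poor or reversed, which would give the C6 epimer of the lactone. Fallback: from 24, Me3SiCHN2 in MeOH–toluene gives the open keto methyl ester F7. Reagent-controlled reduction with (S)-2-methyl-CBS-oxazaborolidine and catecholborane, with the tetrasubstituted alkenyl group as the large substituent, gives the hydroxy ester F8, which closes to 26 on brief contact with Et3N.

**Step 18.** Acylation of the hindered C8 alcohol may be slow at a temperature the diene tolerates, and the angelate may isomerise to the tiglate. Fallback: from 28, carbodiimide coupling with 2-(diphenoxyphosphoryl)propanoic acid gives the phosphonate ester F9. A Z-selective Horner–Wadsworth–Emmons olefination (NaH, THF, −78 °C, then acetaldehyde) builds the angelate double bond and gives 29.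

**Step 19.** Epoxidation may occur on a minor ring conformer (poor facial selectivity at one alkene), or the monoepoxide may open transannularly. Fallback: from 29, reagent-controlled epoxidation with the D-fructose-derived ketone catalyst of the Shi epoxidation (KHSO5, K2CO3 buffer, MeCN–dimethoxymethane–water, 0 °C) is used. For E-trisubstituted alkenes this catalyst delivers oxygen in the sense that gives R,R oxiranes, the configuration required at both sites, and it leads to 31.

## Further compounds

F1 | step 4 | ethyl (4S,7RS)-7-bromo-4-(TBSO)-4,5,6,7-tetrahydro-1-benzofuran-3-carboxylate | CC(C)(C)[Si](C)(C)O[C@H]1CCC(Br)c2occ(C(=O)OCC)c21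
F2 | step 4 | ethyl (4S,7RS)-7-acetoxy-4-(TBSO)-4,5,6,7-tetrahydro-1-benzofuran-3-carboxylate | CC(C)(C)[Si](C)(C)O[C@H]1CCC(OC(C)=O)c2occ(C(=O)OCC)c21
F3 | step 10 | (4S,6RS)-4-(TBSO)-3-[(TBSO)methyl]-6-methyl-5,6-dihydro-1-benzofuran-7(4H)-one | CC(C)(C)[Si](C)(C)O[C@H]1CC(C)C(=O)c2occ(CO[Si](C)(C)C(C)(C)C)c21
F4 | step 10 | (4S,6R)-4-(TBSO)-3-[(TBSO)methyl]-6-methyl-6-vinyl-5,6-dihydro-1-benzofuran-7(4H)-one | CC(C)(C)[Si](C)(C)O[C@H]1C[C@](C)(C=C)C(=O)c2occ(CO[Si](C)(C)C(C)(C)C)c21
F5 | step 10 | (4S,6R,7S)-4-(TBSO)-3-[(TBSO)methyl]-6-methyl-7-(prop-1-en-2-yl)-6-vinyl-4,5,6,7-tetrahydro-1-benzofuran-7-ol | CC(C)(C)[Si](C)(C)O[C@H]1C[C@](C)(C=C)[C@@](O)(C(C)=C)c2occ(CO[Si](C)(C)C(C)(C)C)c21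
F6 | step 11 | (8S,1(10)E,4Z)-8,13-bis(TBSO)-5-(trimethylsilyloxy)-6,12-epoxygermacra-1(10),4,6,11-tetraene | CC(C)(C)[Si](C)(C)O[C@H]1C/C(C)=C/CC/C(C)=C(\O[Si](C)(C)C)c2occ(CO[Si](C)(C)C(C)(C)C)c21
F7 | step 15 | methyl (8S,1(10)E,4E)-8,13-bis(TBSO)-6-oxogermacra-1(10),4,7(11)-trien-12-oate | CC(C)(C)[Si](C)(C)O[C@H]1C/C(C)=C/CC/C(C)=C/C(=O)/C1=C(\C(=O)OC)CO[Si](C)(C)C(C)(C)C
F8 | step 15 | methyl (6R,8S,1(10)E,4E)-8,13-bis(TBSO)-6-hydroxygermacra-1(10),4,7(11)-trien-12-oate | CC(C)(C)[Si](C)(C)O[C@H]1C/C(C)=C/CC/C(C)=C/[C@@H](O)/C1=C(\C(=O)OC)CO[Si](C)(C)C(C)(C)C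
F9 | step 18 | (6R,8S,1(10)E,4E)-13-acetoxy-8-[2-(diphenoxyphosphoryl)propanoyloxy]germacra-1(10),4,7(11)-trien-12,6-olide | CC(P(=O)(Oc1ccccc1)Oc1ccccc1)C(=O)O[C@H]1C/C(C)=C/CC/C(C)=C/[C@H]2OC(=O)C(COC(C)=O)=C12
F0 | step 19 | none | none
A1 | alternative 1 | head-to-head trans-fused tricyclo[4.4.0.0(2,5)]decanone methyl ester (racemate, one enantiomer drawn) | O=C1CCC[C@@]2(C)[C@H]1[C@@]3(C(=O)OC)CC[C@@H]23
A2 | alternative 1 | 3-methylcyclohex-2-enone | CC1=CC(=O)CCC1
A3 | alternative 1 | methyl cyclobut-1-ene-1-carboxylate | COC(=O)C1=CCC1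
A4 | alternative 2 | (6R,8S,1(10)E,4E)-8-(TBSO)germacra-1(10),4,7(11)-trien-12,6-olide with C13 as allyl ester | CC(C)(C)[Si](C)(C)O[C@H]1C/C(C)=C/CC/C(C)=C/[C@H]2OC(=O)C(C(=O)OCC=C)=C12
A5 | alternative 3 | (1(10)E,2Z,4E)-germacra-1(10),2,4-trien-12,6-olide | C[C@H]1[C@@H]2CC/C(C)=C/C=C\C(C)=C\[C@H]2OC1=O
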